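**Remark on the chemistry (assumption):** ring A is the benzoyl ring (C1A bears the ester carbonyl, C2A the hydroxyl, C4A the methoxy group, C6A the methyl group). Ring B is the benzoic acid ring (C1B bears CO2H, O2B is the hydroxyl oxygen on C2B, O4B the ester oxygen on C4B, C6B bears the pentyl chain). The target has no stereocenter, so no step sets or endangers a configuration.

## The problem

Compound 22 is a depside. Its two benzene rings share no carbon–carbon bond and are joined only by an aryl ester from the carbonyl carbon on C1A to O4B, so the task is to build two substitution patterns and one ester, not a ring system. With no stereocenter, every difficulty is one of regiochemistry and chemoselectivity. The ester carbonyl stands between C2A–OH and C6A–CH3, and the oxygen it must reach, O4B, lies para to the ring B carboxyl and is a weak nucleophile, so the conventional acylation is a hindered coupling. Four phenolic oxygens must end in four different states (C4A methylated, C2A free, O2B free, O4B acylated) beside a free carboxylic acid. The aryl ester will not survive hydroxide, alkoxides, amines or long heating, and the 2-hydroxybenzoic acid of ring B loses CO2 when heated, so the late steps must be neutral, or Lewis acidic and cold. The feature that invites an unusual solution is the sequence C6A(CH3)–C1A(acyl)–C2A(O) on ring A. A benzyne with its triple bond between C1A and C6A and a methoxy group on C2A is polarized so that a carbon nucleophile enters at C6A and an acyl group is then taken up at C1A. If that acyl group is the ester carbonyl of a malonate already bound to O4B, the hindered ester and the C6A carbon arrive in one operation.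

## Retrosynthesis

**Phenol and acid unmasking (22 ← 21 ← 20).** The O–CH3 bond at C2A is cut last, and before it the two benzyl–oxygen bonds on ring B. Carrying ring A as a symmetric 3,5-dimethoxy unit is what guarantees a single aryne later. The two ethers can be told apart at the end because only the C2A ether can chelate a Lewis acid together with the ester carbonyl. Hydrogenolysis of 20 to 21 is placed before the BCl3 step so that BCl3 is asked to do one thing only. A single BCl3 treatment of 20 was considered, but cleavage of a benzyl ester by BCl3 is less dependable than hydrogenolysis.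

**The C6A methyl group (20 ← 19 ← 18).** Retrosynthetically a carboxyl group is added to the C6A methyl carbon, first as the acid 19 and then as the tert-butyl ester 18. This extra carbon is what makes the future methyl carbon a stabilized carbanion in the key step. The forward steps are acidolysis and a radical hydrodecarboxylation. Neither may use strong base, because an arylacetate carboxylate sits next to the aryl ester.

**Key disconnection (18 ← 8 + 17).** Two bonds on ring A are cut, C6A–CH2 and C1A–C(=O), which is the reverse of inserting an aryne into the CH2–C(=O)OAr bond of a malonate. The neighbouring cut, the ester C–O bond, would require a di-ortho-substituted ring A acid to be activated toward a deactivated phenol. The insertion instead makes the ester bond earlier, at an unhindered malonyl carbon (17), and lets the aryl anion collect the intact ester intramolecularly. The precursors are much simpler: the silyl triflate 8 carries all of ring A, and 17 carries ring B with its protecting groups. The forward reaction must be regioselective on the aryne and must choose the aryl ester carbonyl over the tert-butyl ester carbonyl.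

**Aryne precursor (8 ← 6 ← 2 ← 1).** The C–Si and O–S bonds of 8 are cut back to 3,5-dimethoxyphenol 1. A carbamate on the phenol oxygen (2) directs lithiation to the carbon between it and a methoxy group; silylation gives 6, and carbamate removal with triflation in one flask gives 8. The alternative of ortho-bromination and silyl migration suffers from a regiochemical question in the bromination.

**Ring B malonate (17 ← 15 + 16; 15 ← 14 ← 13 ← 12 ← 10 ← 9).** The malonyl C–O bond is cut to the phenol 15 and the half-ester 16. Phenol 15 needs benzyl on the carboxyl and on O2B but a free O4B, which is the reverse of the natural reactivity order of the two phenols. Hence O4B is silylated first (13), O2B is benzylated (14) and the silyl group is removed (15). The benzyl ester 12 comes from olivetolic acid 10 and benzyl bromide 11, and 10 from olivetol 9 by ortho-carboxylation. Benzyl is chosen for both positions because it is inert to fluoride, to CF3CO2H and to the radical step, and leaves under neutral conditions.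

## Roads not taken

**Alternative 1:** The cut goes through ring B itself, at C1B–C6B and C2B–C3B, leading back to dibenzyl malonate A1 and (E)-non-3-en-2-one A2.
- Forward step: base-mediated Michael addition of A1 to A2, then Claisen closure of the methyl ketone enolate on one benzyl ester in the same flask, would give the racemic trans cyclohexenone A3 (enol form). An oxidation would then aromatize A3 to 12.
- Merits: cheap acyclic materials, a carboxyl position fixed by construction, and the benzyl ester already in place. The two stereocenters of A3 vanish on aromatization and need no control.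
- Weak points: the key step is spent on the ring that olivetol 9 supplies ready-made, and an extra oxidation must stop at the resorcylate without halogenating it. It does nothing for the real problems, the hindered ester and ring A.
- Comparison: it reaches 12 in two steps, as many as steps 4 and 5, and with better regiochemical assurance than the carboxylation of step 4. On that stretch it is at least as good, and the chosen plan sets against it only that 9 is bought with the ring made. It is an alternative supply of 12, not a rival answer to the ester.

**Alternative 2:** Ring A is cut at C1A–C2A and C5A–C6A, a retro-Diels–Alder step to 1,3-dimethoxy-1-[(trimethylsilyl)oxy]buta-1,3-diene A4 and the but-2-ynoate A5, which would come from 12 by acylation at O4B.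
- Forward step: cycloaddition with the nucleophilic diene terminus bonding to the methyl-bearing alkyne carbon, then 1,4-elimination of the C2A alkoxy group and desilylation on acidic work-up, would give A6. Hydrogenolysis of its benzyl ester would give 22.
- Merits: as in the chosen plan, the hindered ester is never made by acylation. Ring A arrives with C2A–OH free and C4A–OCH3 in place, so demethylation, decarboxylation and O2B protection all fall away.
- Weak points: 3-substituted alkynoates are reluctant dienophiles toward ketene acetal dienes and need heat, which the hydrolytically fragile A4 tolerates poorly. A5 is also a Michael acceptor and an acyl donor with a phenoxide leaving group, so open-chain conjugate adducts, silyl transfer to the free O2B hydroxyl and acyl transfer compete with ring closure.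
- Comparison: in step count this road is clearly better, roughly half the length, and its reaction type is known for alkyl alkynoates. The chosen plan sets against it a bond-forming event at or below room temperature, regiochemistry dictated by one substituent, and bench-stable partners, and it accepts four finishing steps as the price. Should the chosen key step fail outright, this would be the first road to try.

**Alternative 3:** The cut is again in ring A, at C1A–C6A (aldol) together with the ester C–O bond. The precursors are 6-(2,4-dioxopentyl)-2,2-dimethyl-4H-1,3-dioxin-4-one A7 and 12.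
- Forward step: heating A7 with 12 would unveil a transient acylketene that acylates O4B to give the aryl 3,5,7-trioxooctanoate A8. A tertiary amine would then bring about C1A–C6A aldol condensation and dehydration to the resorcylate A9. Methylation of the one non-chelated phenol (C4A–OH) and hydrogenolysis would finish.
- Merits: it is biomimetic, makes ester and ring in one flask, needs no O2B protection, and the ring-forming sequence is well established with alcohols as ketene traps.
- Weak points: A7 takes several steps and is a sensitive polyketone. A8 is an aryl β-keto ester that can re-expel the ring B phenoxide under the amine or close through oxygen to a pyranone. The late methylation is one more selectivity question, posed in base beside the depside ester.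
- Comparison: the length is similar or slightly shorter, and the precedent for the key step is better than for the chosen one. The chosen plan sets against it robust aromatic intermediates, a C4A methyl ether present from the start, and a chelation-controlled demethylation in place of a selective methylation. Both plans expose an aryl ester with acidic α-hydrogens to base; the chosen plan does so at lower temperature.

Key step: step 10

## Route

Step 1
Reactants: 1 3,5-dimethoxyphenol
Product: 2 3,5-dimethoxyphenyl N-(propan-2-yl)carbamate
Conditions: i-PrNCO, Et3N (cat.), CH2Cl2, rt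
Reagents that add atoms: isopropyl isocyanate, CC(C)N=C=O
Why: Base-catalysed addition of the phenol to the isocyanate (carbamoylation) is clean and gives the N–H carbamate that serves as a removable directing group for ortho-silylation.

Step 2
Reactants: 2 3,5-dimethoxyphenyl N-(propan-2-yl)carbamate
Product: 6 3,5-dimethoxy-2-(trimethylsilyl)phenyl N-(propan-2-yl)carbamate, via N-silyl carbamate 3 (not isolated), via aryllithium 4 (not isolated), via N-silyl arylsilane 5 (not isolated)
Conditions: TBSOTf, TMEDA, Et2O, 0 °C to rt; n-BuLi, TMEDA, −78 °C; Me3SiCl, −78 °C to rt; aq. NaHSO4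
Reagents that add atoms: chlorotrimethylsilane, C[Si](C)(C)Cl; tert-butyldimethylsilyl trifluoromethanesulfonate, CC(C)(C)[Si](C)(C)OS(=O)(=O)C(F)(F)F (its silyl group is held only in 3 to 5); n-butyllithium, [Li]CCCC (its lithium is held only in 4)
Why: Directed ortho-metalation: N-silylation removes the acidic N–H, and the carbamate on C1 and the methoxy group on C3 together direct lithiation to the carbon between them (C2 and C6 are equivalent by symmetry), while −78 °C holds back the anionic Fries shift. Me3SiCl quenches the aryllithium and the labile N–Si bond is hydrolysed on work-up.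

Step 3
Reactants: 6 3,5-dimethoxy-2-(trimethylsilyl)phenyl N-(propan-2-yl)carbamate
Product: 8 3,5-dimethoxy-2-(trimethylsilyl)phenyl trifluoromethanesulfonate, via silylphenol 7 (not isolated)
Conditions: DBU, Et2NH, MeCN, 40 °C; then PhNTf2, rt
Reagents that add atoms: N-phenylbis(trifluoromethanesulfonimide), O=S(=O)(N(c1ccccc1)S(=O)(=O)C(F)(F)F)C(F)(F)F
Why: DBU removes the carbamate N–H and the aryloxide is expelled by an E1cB path, the isocyanate being scavenged by Et2NH. The aryloxide is then triflated in the same flask by PhNTf2, which is mild enough to leave the C–Si bond untouched.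

Step 4
Reactants: 9 olivetol (5-pentylbenzene-1,3-diol)
Product: 10 olivetolic acid (2,4-dihydroxy-6-pentylbenzoic acid)
Conditions: CH3OMgOCO2CH3 (2 M in DMF), 120 °C, N2; then cold aq. HCl
Reagents that add atoms: methoxymagnesium methyl carbonate, COC(=O)O[Mg]OC
Why: Kolbe–Schmitt-type carboxylation: magnesium chelation between a phenoxide oxygen and the incoming carboxylate delivers CO2 ortho to a hydroxyl, and the position ortho to one hydroxyl and para to the other is the expected site for a 5-alkylresorcinol.

Step 5
Reactants: 10 olivetolic acid; 11 benzyl bromide
Product: 12 benzyl 2,4-dihydroxy-6-pentylbenzoate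
Conditions: KHCO3, DMF, rt
Reagents that add atoms: none
Why: KHCO3 ionizes only the carboxylic acid, so SN2 alkylation by benzyl bromide gives the ester and leaves both phenols free; room temperature avoids decarboxylation of the acid.

Step 6
Reactants: 12 benzyl 2,4-dihydroxy-6-pentylbenzoate
Product: 13 benzyl 2-hydroxy-6-pentyl-4-{[tri(propan-2-yl)silyl]oxy}benzoate
Conditions: i-Pr3SiCl, imidazole, CH2Cl2, 0 °C to rt
Reagents that add atoms: chlorotri(propan-2-yl)silane, CC(C)[Si](Cl)(C(C)C)C(C)C
Why: The O2B hydroxyl is tied up in a hydrogen bond to the ester carbonyl, so silylation with the bulky chlorosilane should occur at the free and more acidic O4B hydroxyl.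

Step 7
Reactants: 13 benzyl 2-hydroxy-6-pentyl-4-{[tri(propan-2-yl)silyl]oxy}benzoate; 11 benzyl bromide
Product: 14 benzyl 2-(benzyloxy)-6-pentyl-4-{[tri(propan-2-yl)silyl]oxy}benzoate
Conditions: K2CO3, DMF, rt to 40 °C
Reagents that add atoms: none
Why: Williamson etherification of the remaining chelated phenol; the triisopropylsilyl ether is bulky enough to withstand anhydrous K2CO3 at this temperature.

Step 8
Reactants: 14 benzyl 2-(benzyloxy)-6-pentyl-4-{[tri(propan-2-yl)silyl]oxy}benzoate
Product: 15 benzyl 2-(benzyloxy)-4-hydroxy-6-pentylbenzoate
Conditions: Bu4NF, AcOH, THF, 0 °C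
Reagents that add atoms: none
Why: Fluoride cleaves the aryl silyl ether; acetic acid buffers the phenoxide so that neither the benzyl ester nor the benzyl ether is touched.

Step 9
Reactants: 15 benzyl 2-(benzyloxy)-4-hydroxy-6-pentylbenzoate; 16 3-tert-butoxy-3-oxopropanoic acid
Product: 17 benzyl 2-(benzyloxy)-4-[(3-tert-butoxy-3-oxopropanoyl)oxy]-6-pentylbenzoate
Conditions: DCC, DMAP (cat.), CH2Cl2, 0 °C to rt
Reagents that add atoms: none
Why: Steglich esterification: the unhindered malonic half-ester is activated by the carbodiimide and trapped by the O4B phenol, so the oxygen–carbonyl bond of the future depside is made at an unhindered acyl carbon.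

Step 10
Reactants: 8 3,5-dimethoxy-2-(trimethylsilyl)phenyl trifluoromethanesulfonate; 17 benzyl 2-(benzyloxy)-4-[(3-tert-butoxy-3-oxopropanoyl)oxy]-6-pentylbenzoate
Product: 18 benzyl 2-(benzyloxy)-4-{[2-(2-tert-butoxy-2-oxoethyl)-4,6-dimethoxybenzoyl]oxy}-6-pentylbenzoate
Conditions: KF, 18-crown-6, THF, 0 °C to rt, slow addition of 8
Reagents that add atoms: none
Why: Proposed new method: fluoride strips the silyl group from 8 and triflate leaves, giving 3,5-dimethoxybenzyne with its triple bond between C1A and C6A; the inductively withdrawing C2A methoxy group distorts the aryne so that the malonate carbanion of 17 adds at C6A, the carbon remote from it, and the aryl anion develops on C1A next to oxygen. That anion adds to the nearby and far more electrophilic aryl ester carbonyl (the tert-butyl ester is shielded), giving a benzocyclobutene alkoxide that opens by cleaving the former malonate C–C bond to a tert-butyl arylacetate enolate stabilized by ring and ester; proton transfer from the next molecule of 17 carries the chain. The net result is insertion of the aryne into the CH2–C(=O)OAr bond, which forms C6A–CH2 and C1A–C(=O) and delivers the di-ortho-substituted aryl ester intramolecularly. The closest known reaction type is the fluoride-induced insertion of arynes into the α-carbon–carbonyl bond of dialkyl malonates and β-keto esters (acyl-alkylation), in which 3-methoxybenzyne shows the same regiochemistry; an aryl alkyl malonate has not been used. No ring is retained (the four-membered alkoxide is transient) and no stereocenter is formed. The step needs regioselectivity on the aryne, secured by the C2A methoxy group and by the symmetry of the 3,5-dimethoxy pattern (one aryne only), and chemoselectivity between the two ester carbonyls, secured by the electrophilicity of the aryl ester and the bulk of the tert-butyl ester. The mild KF/18-crown-6 conditions and slow addition of 8 are chosen to keep the carbanion of 17 from expelling the ring B phenoxide.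

Step 11
Reactants: 18 benzyl 2-(benzyloxy)-4-{[2-(2-tert-butoxy-2-oxoethyl)-4,6-dimethoxybenzoyl]oxy}-6-pentylbenzoate
Product: 19 {2-[(3-(benzyloxy)-4-[(benzyloxy)carbonyl]-5-pentylphenoxy)carbonyl]-3,5-dimethoxyphenyl}acetic acid
Conditions: CF3CO2H, CH2Cl2, 0 °C to rt
Reagents that add atoms: none
Why: Acidolysis of the tert-butyl ester by loss of 2-methylpropene; benzyl ester, benzyl ether, aryl ester and methyl ethers are stable to CF3CO2H at this temperature, and the acid stays un-ionized and is used at once.

Step 12
Reactants: 19 {2-[(3-(benzyloxy)-4-[(benzyloxy)carbonyl]-5-pentylphenoxy)carbonyl]-3,5-dimethoxyphenyl}acetic acid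
Product: 20 benzyl 2-(benzyloxy)-4-[(2,4-dimethoxy-6-methylbenzoyl)oxy]-6-pentylbenzoate
Conditions: 9-mesityl-10-methylacridinium tetrafluoroborate (cat.), (4-ClC6H4S)2 (cat.), 2,6-lutidine (0.2 equiv), ClCH2CH2Cl, blue LEDs, rt
Reagents that add atoms: none
Why: Photocatalytic hydrodecarboxylation, a reaction known for arylacetic acids: the excited acridinium oxidizes the carboxylate, CO2 is lost to give a benzylic radical at the C6A carbon, and the arenethiol formed from the disulfide hands over a hydrogen atom to leave the methyl group. Base is substoichiometric so that little free carboxylate stands next to the aryl ester.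

Step 13
Reactants: 20 benzyl 2-(benzyloxy)-4-[(2,4-dimethoxy-6-methylbenzoyl)oxy]-6-pentylbenzoate
Product: 21 4-[(2,4-dimethoxy-6-methylbenzoyl)oxy]-2-hydroxy-6-pentylbenzoic acid
Conditions: H2 (1 atm), Pd/C (10 wt% Pd), EtOAc, rt
Reagents that add atoms: none
Why: Hydrogenolysis cleaves the benzyl ester and the benzyl ether under neutral conditions that leave the aryl ester and both methyl ethers alone.

Step 14
Reactants: 21 4-[(2,4-dimethoxy-6-methylbenzoyl)oxy]-2-hydroxy-6-pentylbenzoic acid
Product: 22 2-hydroxy-4-[(2-hydroxy-4-methoxy-6-methylbenzoyl)oxy]-6-pentylbenzoic acid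
Conditions: BCl3 (excess), CH2Cl2, −78 to 0 °C; cold aq. work-up
Reagents that add atoms: none
Why: Chelation-controlled ether cleavage: BCl3 binds between the ester carbonyl oxygen and the C2A methoxy oxygen and chloride removes that methyl group, whereas the C4A methoxy group cannot chelate and should survive at low temperature. Excess reagent covers the acid and phenol of ring B, which are released again on aqueous work-up.

## Compound list

1 | 3,5-dimethoxyphenol | COc1cc(O)cc(OC)c1 | starting material
2 | 3,5-dimethoxyphenyl N-(propan-2-yl)carbamate | COc1cc(OC)cc(OC(=O)NC(C)C)c1 | intermediate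
3 | 3,5-dimethoxyphenyl N-[tert-butyl(dimethyl)silyl]-N-(propan-2-yl)carbamate | COc1cc(OC)cc(OC(=O)N(C(C)C)[Si](C)(C)C(C)(C)C)c1 | intermediate (not isolated)
4 | [2-({[tert-butyl(dimethyl)silyl](propan-2-yl)carbamoyl}oxy)-4,6-dimethoxyphenyl]lithium | [Li]c1c(OC)cc(OC)cc1OC(=O)N(C(C)C)[Si](C)(C)C(C)(C)C | intermediate (not isolated)
5 | 3,5-dimethoxy-2-(trimethylsilyl)phenyl N-[tert-butyl(dimethyl)silyl]-N-(propan-2-yl)carbamate | COc1cc(OC)c([Si](C)(C)C)c(OC(=O)N(C(C)C)[Si](C)(C)C(C)(C)C)c1 | intermediate (not isolated)
6 | 3,5-dimethoxy-2-(trimethylsilyl)phenyl N-(propan-2-yl)carbamate | COc1cc(OC)c([Si](C)(C)C)c(OC(=O)NC(C)C)c1 | intermediate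
7 | 3,5-dimethoxy-2-(trimethylsilyl)phenol | COc1cc(O)c([Si](C)(C)C)c(OC)c1 | intermediate (not isolated)
8 | 3,5-dimethoxy-2-(trimethylsilyl)phenyl trifluoromethanesulfonate | COc1cc(OC)c([Si](C)(C)C)c(OS(=O)(=O)C(F)(F)F)c1 | intermediate
9 | olivetol (5-pentylbenzene-1,3-diol) | CCCCCc1cc(O)cc(O)c1 | starting material
10 | olivetolic acid (2,4-dihydroxy-6-pentylbenzoic acid) | CCCCCc1cc(O)cc(O)c1C(=O)O | intermediate
11 | benzyl bromide | BrCc1ccccc1 | starting material
12 | benzyl 2,4-dihydroxy-6-pentylbenzoate | CCCCCc1cc(O)cc(O)c1C(=O)OCc1ccccc1 | intermediate
13 | benzyl 2-hydroxy-6-pentyl-4-{[tri(propan-2-yl)silyl]oxy}benzoate | CCCCCc1cc(O[Si](C(C)C)(C(C)C)C(C)C)cc(O)c1C(=O)OCc1ccccc1 | intermediate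
14 | benzyl 2-(benzyloxy)-6-pentyl-4-{[tri(propan-2-yl)silyl]oxy}benzoate | CCCCCc1cc(O[Si](C(C)C)(C(C)C)C(C)C)cc(OCc2ccccc2)c1C(=O)OCc1ccccc1 | intermediate
15 | benzyl 2-(benzyloxy)-4-hydroxy-6-pentylbenzoate | CCCCCc1cc(O)cc(OCc2ccccc2)c1C(=O)OCc1ccccc1 | intermediate
16 | 3-tert-butoxy-3-oxopropanoic acid | CC(C)(C)OC(=O)CC(=O)O | starting material
17 | benzyl 2-(benzyloxy)-4-[(3-tert-butoxy-3-oxopropanoyl)oxy]-6-pentylbenzoate | CCCCCc1cc(OC(=O)CC(=O)OC(C)(C)C)cc(OCc2ccccc2)c1C(=O)OCc1ccccc1 | intermediate
18 | benzyl 2-(benzyloxy)-4-{[2-(2-tert-butoxy-2-oxoethyl)-4,6-dimethoxybenzoyl]oxy}-6-pentylbenzoate | CCCCCc1cc(OC(=O)c2c(CC(=O)OC(C)(C)C)cc(OC)cc2OC)cc(OCc2ccccc2)c1C(=O)OCc1ccccc1 | intermediate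
19 | {2-[(3-(benzyloxy)-4-[(benzyloxy)carbonyl]-5-pentylphenoxy)carbonyl]-3,5-dimethoxyphenyl}acetic acid | CCCCCc1cc(OC(=O)c2c(CC(=O)O)cc(OC)cc2OC)cc(OCc2ccccc2)c1C(=O)OCc1ccccc1 | intermediate
20 | benzyl 2-(benzyloxy)-4-[(2,4-dimethoxy-6-methylbenzoyl)oxy]-6-pentylbenzoate | CCCCCc1cc(OC(=O)c2c(C)cc(OC)cc2OC)cc(OCc2ccccc2)c1C(=O)OCc1ccccc1 | intermediate
21 | 4-[(2,4-dimethoxy-6-methylbenzoyl)oxy]-2-hydroxy-6-pentylbenzoic acid | CCCCCc1cc(OC(=O)c2c(C)cc(OC)cc2OC)cc(O)c1C(=O)O | intermediate
22 | 2-hydroxy-4-[(2-hydroxy-4-methoxy-6-methylbenzoyl)oxy]-6-pentylbenzoic acid | CCCCCc1cc(OC(=O)c2c(C)cc(OC)cc2O)cc(O)c1C(=O)O | target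

## Step count and least certain steps

Total: 14 steps. Longest linear sequence: 11 steps (steps 4 to 14, from olivetol 9). The ring A branch is 3 steps (steps 1 to 3) and joins at step 10.

**Step 10 (key step, proposed new method).** The most likely failure is loss of the ring B phenoxide from the carbanion of 17 by an E1cB path to a carboxyketene before the aryne is intercepted. The freed phenoxide would then be arylated at oxygen by the aryne. Protonation of the aryl anion in place of acyl capture (plain α-arylation) and a second arylation of the product enolate are further leaks. All follow from the aryl ester being both the intended electrophile and a good leaving group.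

Fallback, using known chemistry and keeping the aryne insertion: it sets out from 8. Treatment of 8 with dibenzyl malonate A1 and fluoride, the established insertion into a symmetric dialkyl malonate, should give benzyl 2-[2-(benzyloxy)-2-oxoethyl]-4,6-dimethoxybenzoate F1. Hydrogenolysis (H2, Pd/C) would give 2-(carboxymethyl)-4,6-dimethoxybenzoic acid F2. The acridinium-photocatalysed hydrodecarboxylation of step 12, which can act only on the arylacetic carboxyl, would give 2,4-dimethoxy-6-methylbenzoic acid F3. Acylation of phenol 15 with F3 through its mixed trifluoroacetic anhydride ((CF3CO)2O, toluene, rt) comes back to the route at 20. The hindered ester is then made by conventional acylation, which costs the convergence of the plan but not the disconnection of ring A.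

**Step 12.** The most likely failure is acyl transfer by neighbouring-group attack. The arylacetate carboxylate can add to the adjacent aryl ester carbonyl through a six-membered transition state and expel the ring B phenoxide, forming a homophthalic anhydride that reopens at its more reactive carbonyl to the wrong ester. Unproductive oxidation of the electron-rich rings by the excited acridinium is a lesser concern.

Fallback: from 19, carbodiimide coupling without base (DCC, 1-hydroxypyridine-2(1H)-thione, CH2Cl2, dark) would give the thiohydroxamate ester 2-thioxopyridin-1(2H)-yl {2-[(3-(benzyloxy)-4-[(benzyloxy)carbonyl]-5-pentylphenoxy)carbonyl]-3,5-dimethoxyphenyl}acetate F4. Irradiation with visible light in the presence of excess 2-methylpropane-2-thiol (Barton decarboxylation, a radical chain in which no carboxylate appears) returns to the route at 20.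

**Step 4.** The most likely failures are carboxylation at the wrong ring position (C2, between the two hydroxyls), incomplete conversion because the carboxylation is reversible, and decarboxylation during work-up.

Fallback: from 9, Vilsmeier–Haack formylation (POCl3, DMF), which attacks para to one hydroxyl, would give 2,4-dihydroxy-6-pentylbenzaldehyde F5. Silylation of the non-chelated hydroxyl (i-Pr3SiCl, imidazole) would give 2-hydroxy-6-pentyl-4-{[tri(propan-2-yl)silyl]oxy}benzaldehyde F6. Benzylation (11, K2CO3, DMF) would give 2-(benzyloxy)-6-pentyl-4-{[tri(propan-2-yl)silyl]oxy}benzaldehyde F7. Pinnick oxidation (NaClO2, NaH2PO4, 2-methylbut-2-ene, t-BuOH–H2O) would give 2-(benzyloxy)-6-pentyl-4-{[tri(propan-2-yl)silyl]oxy}benzoic acid F8. Esterification with 11 and K2CO3 returns to the route at 14.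

**Step 7.** The most likely failure is loss or migration of the silyl group under carbonate, after which benzylation also takes place at O4B.

Fallback: from 12, selective allylation of the non-chelated hydroxyl (3-bromoprop-1-ene, K2CO3, acetone) would give benzyl 2-hydroxy-6-pentyl-4-(prop-2-en-1-yloxy)benzoate F9. Benzylation (11, K2CO3, DMF) would give benzyl 2-(benzyloxy)-6-pentyl-4-(prop-2-en-1-yloxy)benzoate F10. Deallylation with Pd(PPh3)4 and morpholine returns to the route at 15; the base-stable allyl ether replaces the silyl ether as the temporary group.

## Further compounds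

F1 | step 10 | benzyl 2-[2-(benzyloxy)-2-oxoethyl]-4,6-dimethoxybenzoate | COc1cc(OC)c(C(=O)OCc2ccccc2)c(CC(=O)OCc2ccccc2)c1
F2 | step 10 | 2-(carboxymethyl)-4,6-dimethoxybenzoic acid | COc1cc(OC)c(C(=O)O)c(CC(=O)O)c1
F3 | step 10 | 2,4-dimethoxy-6-methylbenzoic acid | COc1cc(C)c(C(=O)O)c(OC)c1
F4 | step 12 | 2-thioxopyridin-1(2H)-yl {2-[(3-(benzyloxy)-4-[(benzyloxy)carbonyl]-5-pentylphenoxy)carbonyl]-3,5-dimethoxyphenyl}acetate | CCCCCc1cc(OC(=O)c2c(CC(=O)On3ccccc3=S)cc(OC)cc2OC)cc(OCc2ccccc2)c1C(=O)OCc1ccccc1
F5 | step 4 | 2,4-dihydroxy-6-pentylbenzaldehyde | CCCCCc1cc(O)cc(O)c1C=O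
F6 | step 4 | 2-hydroxy-6-pentyl-4-{[tri(propan-2-yl)silyl]oxy}benzaldehyde | CCCCCc1cc(O[Si](C(C)C)(C(C)C)C(C)C)cc(O)c1C=O
F7 | step 4 | 2-(benzyloxy)-6-pentyl-4-{[tri(propan-2-yl)silyl]oxy}benzaldehyde | CCCCCc1cc(O[Si](C(C)C)(C(C)C)C(C)C)cc(OCc2ccccc2)c1C=O
F8 | step 4 | 2-(benzyloxy)-6-pentyl-4-{[tri(propan-2-yl)silyl]oxy}benzoic acid | CCCCCc1cc(O[Si](C(C)C)(C(C)C)C(C)C)cc(OCc2ccccc2)c1C(=O)O
F9 | step 7 | benzyl 2-hydroxy-6-pentyl-4-(prop-2-en-1-yloxy)benzoate | CCCCCc1cc(OCC=C)cc(O)c1C(=O)OCc1ccccc1
F10 | step 7 | benzyl 2-(benzyloxy)-6-pentyl-4-(prop-2-en-1-yloxy)benzoate | CCCCCc1cc(OCC=C)cc(OCc2ccccc2)c1C(=O)OCc1ccccc1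
A1 | alternative 1 | dibenzyl malonate | O=C(CC(=O)OCc1ccccc1)OCc1ccccc1
A2 | alternative 1 | (E)-non-3-en-2-one | CCCCC/C=C/C(C)=O
A3 | alternative 1 | benzyl trans-4-hydroxy-2-oxo-6-pentylcyclohex-3-ene-1-carboxylate (racemic, enol form, one enantiomer drawn) | CCCCC[C@@H]1CC(O)=CC(=O)[C@H]1C(=O)OCc1ccccc1
A4 | alternative 2 | 1,3-dimethoxy-1-[(trimethylsilyl)oxy]buta-1,3-diene | COC(=C)C=C(OC)O[Si](C)(C)C
A5 | alternative 2 | benzyl 4-(but-2-ynoyloxy)-2-hydroxy-6-pentylbenzoate | CCCCCc1cc(OC(=O)C#CC)cc(O)c1C(=O)OCc1ccccc1
A6 | alternative 2 | benzyl 2-hydroxy-4-[(2-hydroxy-4-methoxy-6-methylbenzoyl)oxy]-6-pentylbenzoate | CCCCCc1cc(OC(=O)c2c(C)cc(OC)cc2O)cc(O)c1C(=O)OCc1ccccc1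
A7 | alternative 3 | 6-(2,4-dioxopentyl)-2,2-dimethyl-4H-1,3-dioxin-4-one | CC(=O)CC(=O)CC1=CC(=O)OC(C)(C)O1
A8 | alternative 3 | benzyl 2-hydroxy-6-pentyl-4-[(3,5,7-trioxooctanoyl)oxy]benzoate | CCCCCc1cc(OC(=O)CC(=O)CC(=O)CC(C)=O)cc(O)c1C(=O)OCc1ccccc1
A9 | alternative 3 | benzyl 4-[(2,4-dihydroxy-6-methylbenzoyl)oxy]-2-hydroxy-6-pentylbenzoate | CCCCCc1cc(OC(=O)c2c(C)cc(O)cc2O)cc(O)c1C(=O)OCc1ccccc1
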